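Locants follow germacrane numbering throughout (C1 ketone carbon, C4=C5 ring alkene, C6 lactone carbinol, C7=C11, C8, C10, C12 lactone carbonyl, C13 acetoxymethyl); in the bicyclic intermediates this coincides with guaiane numbering (C1 and C5 at the ring fusion). Nothing here has been tested experimentally; all outcomes are expectations.

## Analysis of the target

Compound 39 is a ten-membered carbocycle (C1–C10) fused across C6–C7 to a butenolide (O6–C12(=O)–C11=C7). The ring carries a ketone at C1, an E-trisubstituted alkene C4=C5, a methacrylate at C8, and a tertiary acetate and methyl at C10. There are three stereocentres, C6 (R), C8 (S) and C10 (R). Their oxygen substituents all lie on the same face of the ring, and each is separated from the next by one carbon (C7, C9), so none can be set from its neighbour by a simple 1,2-relationship. The sensitive sites are as follows: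
- C6–H is both the γ-hydrogen of the butenolide and allylic to C4=C5, so it epimerises under base.
- The C8 ester and the C13 acetate are both allylic to C7=C11.
- The C1 ketone faces the C4=C5 alkene across the ring, which invites acid-induced transannular closure.
- The C10 acetate sits on a tertiary α-ketol.

The difficulty is the medium ring with its E alkene, together with the order in which these groups can be introduced. The strategy rests on the relationship C1(=O)–C2–C3–C4=C5: this is what remains when the C1–C5 bond shared by a five-membered ring (C1–C5) and a seven-membered ring (C1, C5–C10) is cut while an electrofuge leaves C4.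

## Retrosynthetic reasoning

**Lactone (39 from 37).** The O6–C12 bond and the C6–H bond are cut, leading back to the keto ester 37 with a Z-configured C7=C11 alkylidene. Cutting here leaves the base- and acid-labile butenolide to the last step and lets a chiral reduction catalyst set C6, the one centre with no nearby controller. The forward step must reduce the C6 dienone carbonyl in preference to the hindered C1 ketone, after which the ester, held cis to C6, closes on its own.

**Acyl groups (37 from 33).** The methacrylate and the tertiary acetate are traced back to a silyl ether at O8 and a methoxymethyl ether at O10 in 33. The exchange is placed before the lactone exists and while C4=C5 is still conjugated to C6=O, so the Lewis acid used on the acetal cannot trigger a transannular reaction. O8 is acylated before O10 is freed, so a free hydroxyl never sits next to an acyl group that could migrate to it.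

**Ring expansion (33 from 31).** The C4=C5 π bond and the C1 carbonyl are reconnected as a C1–C5 σ bond, with a C1 hydroxyl and a trimethylstannyl group on C4. This turns the ten-membered ring into a cis-fused five–seven bicycle, 31. The gain is that no medium ring has to be closed by bond formation, and the alkene geometry is fixed by two stereocentres of a rigid cyclopentane. The forward step must break C1–C5 rather than C1–C10 or C1–C2.

**C7=C11 (31 from 25 and 27).** The alkylidene ester is disconnected at C7=C11 into the ketone 25 and the keto ester 27 (aldol addition, then syn dehydration). This is done on the bicycle and not after ring expansion: in the ring-expanded dione the C1 and C6 ketones would both enolise (at C2 and C7) with no reliable preference. In 25, C6 is the only carbonyl and its other α-position, C5, is a methine between two quaternary carbons. The plain stannyl hydroazulenone 24 is therefore an isolated intermediate, and the alkylidene ester rides through the ring expansion as a spectator.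

**C4–Sn (24 from 21).** The tin is removed from C4 together with H5, giving the enone 21. The forward conjugate addition of the stannyl anion 23 to the C4=C5–C6=O unit must deliver tin and then the proton to the same face.

**Seven-membered ring (21 from 19).** The C7–C8 bond is cut (aldol), giving the methyl ketone–aldehyde 19. This closure makes the C8 stereocentre inside a ring, where the C1 and C10 oxygens can hold the aldehyde oxygen on their face.

**Five-membered ring (19 from 16).** The C4=C5 bond is cut (ring-closing metathesis), with adjustment of oxidation level at C6 and C8, giving the diene 16. A tetrasubstituted alkene is most accessible by metathesis when it closes a five-membered ring.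

**C1 carbinol (16 from 12 and 14; 12 from 7 and 10).** The two carbon arms on C1 are removed one after the other, back to the amide 7. The alkenyl arm (from 10) is added first and the alkyl arm (from 14) second. The ketone 12 that receives the second arm then has no α-hydrogen, and chelation between the C1 carbonyl and the C10 ether oxygen steers the nucleophile to the face that gives the (1S) carbinol.

**C10 (7 from 1).** The quaternary C10 with its oxygen and methyl comes unchanged from (R)-citramalic acid 1. Its α-carboxyl becomes C1 and the β-carboxyl, after reduction, becomes C8. No step has to create this centre.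

## Alternatives that were turned down

**Alternative 1:** The C6–C7 bond and the lactone C–O bond are cut. The forward key step treats the open-chain aldehyde–allylic bromide A1 with CrCl2 (divalent chromium): the allylchromium attacks the C6 aldehyde through C7 and the alkoxide closes onto the ester, giving the α-methylene lactone A2.
- For it: it is convergent and makes the ring, the lactone and C6 in one operation, and intramolecular allylation has good precedent for medium rings. On convergence it is stronger than the chosen route.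
- Against it: A1 carries the α-acetoxy ketone, which divalent chromium can deoxygenate. The closure creates a C7–H stereocentre that the target does not have. The exocyclic alkene of A2 must then be moved to C7=C11 with oxidation at C13, at a stage where C6–H and C8–H are also allylic. The cis/trans outcome at C6/C7 depends on a flexible ten-membered transition state.
- Comparison: the chosen route gives up convergence but has no macrocyclisation, and it places the C7=C11 alkene and the C13 oxygen by a C–C bond-forming step with no later transposition.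

**Alternative 2:** The C7–C8 bond is cut. NiCl2/CrCl2 (catalytic nickel, divalent chromium) couples the enol triflate of the tetronate with the C8 aldehyde in A3, giving the hydroxy lactone A4.
- For it: the butenolide with its C13 acetate is complete before the ring is closed, and the free C8 hydroxyl of A4 needs only acylation. In the number of steps after ring formation it is clearly better than the chosen route.
- Against it: the C8 stereocentre is formed during the ten-membered ring closure with no local control. The triflate of A3 is a vinylogous acyl triflate with an acidic, doubly allylic C6–H. The C1 ketone is a competing electrophile. High dilution and excess chromium are needed.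
- Comparison: the chosen route sets C8 in a seven-membered ring under chelation and closes no medium ring.

**Alternative 3:** The C3–C4 bond is cut. Pd(OAc)2 with a biarylphosphine and Cs2CO3 opens the C1 cyclopropanol of A5 to a palladium homoenolate that couples with the C4 alkenyl iodide, giving the acetonide A6.
- For it: the C1 ketone and the ring are made together, the alkene geometry is carried over from the iodide, and one acetonide protects O8 and O10. It is the shortest on paper.
- Against it: ring-opening cross-coupling of a cyclopropanol has not been used to close a ten-membered ring, and β-hydride elimination of the homoenolate to an enone is the expected side reaction. Cs2CO3 meets the epimerisable C6–H. The acetonide must come off with acid when the C1 ketone and the C4=C5 alkene are already facing each other, and the tertiary acetate is then put on last.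
- Comparison: the chosen route is longer, but its ring-forming event belongs to a known reaction type and its stereocentres are set in five- and seven-membered rings.

Key step: step 22

## Route

Remarks on the chemistry:
- Racemic 8 is used, so 12, 16, 17 and 18 are pairs of epimers at C6; this centre becomes a carbonyl in step 13.
- 29 forms as diastereomers at C7 and C11; both become sp2 in step 20.
- Methyl 2-(acetoxymethyl)acrylate 26 is taken as a purchased compound.

Step 1
Reactants: 1 (R)-citramalic acid
Product: 2 2-[(4R)-2,2,4-trimethyl-5-oxo-1,3-dioxolan-4-yl]acetic acid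
Conditions: Me2C(OMe)2, p-TsOH (cat.), CH2Cl2, 25 °C
Reagents that add atoms: 2,2-dimethoxypropane, COC(C)(C)OC
Why: Acetal exchange ties the tertiary hydroxyl and its geminal carboxyl into a 1,3-dioxolan-4-one and leaves the CH2CO2H arm (later C8) free; the quaternary centre cannot epimerise.

Step 2
Reactants: 2 2-[(4R)-2,2,4-trimethyl-5-oxo-1,3-dioxolan-4-yl]acetic acid
Product: 4 (3R)-3-hydroxy-3-methyloxolan-2-one, via hydroxyethyl dioxolanone 3 (not isolated)
Conditions: BH3·SMe2, THF, 0 to 25 °C; MeOH; then p-TsOH (cat.), CH2Cl2, 25 °C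
Reagents that add atoms: none
Why: Borane reduces the free carboxylic acid much faster than the lactone-type carbonyl; acid then lets the new primary alcohol displace acetone (translactonisation to the five-membered lactone).

Step 3
Reactants: 4 (3R)-3-hydroxy-3-methyloxolan-2-one
Product: 5 (3R)-3-(methoxymethoxy)-3-methyloxolan-2-one
Conditions: MeOCH2Cl, i-Pr2NEt, Bu4NI (cat.), ClCH2CH2Cl, 60 °C
Reagents that add atoms: chloromethyl methyl ether, COCCl
Why: O-alkylation of the hindered tertiary alcohol by the reactive α-chloro ether; the acetal survives all organometallic steps and its oxygen can chelate magnesium, cerium and lithium in steps 10 and 14.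

Step 4
Reactants: 5 (3R)-3-(methoxymethoxy)-3-methyloxolan-2-one
Product: 6 (2R)-4-hydroxy-N-methoxy-2-(methoxymethoxy)-N,2-dimethylbutanamide
Conditions: MeNH(OMe)·HCl, i-PrMgCl, THF, −20 to 0 °C
Reagents that add atoms: N,O-dimethylhydroxylamine hydrochloride, CNOC.Cl
Why: Aminolysis of the lactone by the chloromagnesium amide (Weinreb amide formation); the stereocentre is not involved.

Step 5
Reactants: 6 (2R)-4-hydroxy-N-methoxy-2-(methoxymethoxy)-N,2-dimethylbutanamide
Product: 7 (2R)-4-[(tert-butyldimethylsilyl)oxy]-N-methoxy-2-(methoxymethoxy)-N,2-dimethylbutanamide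
Conditions: t-BuMe2SiCl, imidazole, DMF, 25 °C
Reagents that add atoms: tert-butyldimethylsilyl chloride, CC(C)(C)[Si](C)(C)Cl
Why: Silylation stops relactonisation and masks the C8 oxygen through the two additions at C1.

Step 6
Reactants: 8 but-3-yn-2-ol
Product: 9 3-bromobut-3-en-2-ol
Conditions: Et4NBr·HBr, CH2Cl2, 40 °C
Reagents that add atoms: tetraethylammonium hydrogen dibromide, CC[N+](CC)(CC)CC.[Br-].Br
Why: Markovnikov hydrobromination of a terminal alkyne by the hydrogen dibromide salt, a reaction known for propargylic alcohols, puts bromine on the internal carbon (later C5).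

Step 7
Reactants: 9 3-bromobut-3-en-2-ol
Product: 10 [(3-bromobut-3-en-2-yl)oxy](tert-butyl)dimethylsilane
Conditions: t-BuMe2SiCl, imidazole, CH2Cl2, 25 °C
Reagents that add atoms: tert-butyldimethylsilyl chloride, CC(C)(C)[Si](C)(C)Cl
Why: Standard silylation; a silyl ether at C6 does not chelate and so does not compete with the C10 ether in step 10.

Step 8
Reactants: 7 (2R)-4-[(tert-butyldimethylsilyl)oxy]-N-methoxy-2-(methoxymethoxy)-N,2-dimethylbutanamide; 10 [(3-bromobut-3-en-2-yl)oxy](tert-butyl)dimethylsilane
Product: 12 (5R)-2,7-bis[(tert-butyldimethylsilyl)oxy]-5-(methoxymethoxy)-5-methyl-3-methylideneheptan-4-one, via alkenyllithium 11 (not isolated)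
Conditions: 10, t-BuLi (2 equiv), Et2O, −78 °C; then 7, −78 to −20 °C; aq. NH4Cl
Reagents that add atoms: none
Why: Bromine–lithium exchange gives the alkenyllithium, which adds once to the Weinreb amide (stable chelated adduct) and releases the ketone on work-up; this forms the C1–C5 bond.

Step 9
Reactants: 13 3-methylbut-3-en-1-ol
Product: 14 4-bromo-2-methylbut-1-ene
Conditions: CBr4, PPh3, CH2Cl2, 0 °C
Reagents that add atoms: carbon tetrabromide, BrC(Br)(Br)Br
Why: Appel bromination of the primary homoallylic alcohol.

Step 10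
Reactants: 12 (5R)-2,7-bis[(tert-butyldimethylsilyl)oxy]-5-(methoxymethoxy)-5-methyl-3-methylideneheptan-4-one; 14 4-bromo-2-methylbut-1-ene
Product: 16 (4S,5R)-2,7-bis[(tert-butyldimethylsilyl)oxy]-5-(methoxymethoxy)-5-methyl-3-methylidene-4-(3-methylbut-3-en-1-yl)heptan-4-ol, via Grignard reagent 15 (not isolated)
Conditions: 14, Mg, THF, 25 °C; CeCl3, THF, −78 °C; then 12, −78 °C
Reagents that add atoms: none
Why: The organocerium reagent adds 1,2 to a ketone that has no α-hydrogen; the metal is chelated between the C1 carbonyl and the C10 acetal oxygen and the nucleophile passes the C10 methyl group (Cram chelate model), giving the (1S) carbinol with O1 and O10 on the same side of the later seven-membered ring. A minor C1 epimer would not be lost, because C1 becomes a carbonyl in step 22.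

Step 11
Reactants: 16 (4S,5R)-2,7-bis[(tert-butyldimethylsilyl)oxy]-5-(methoxymethoxy)-5-methyl-3-methylidene-4-(3-methylbut-3-en-1-yl)heptan-4-ol
Product: 17 (1S)-1-{(2R)-4-[(tert-butyldimethylsilyl)oxy]-2-(methoxymethoxy)butan-2-yl}-2-{1-[(tert-butyldimethylsilyl)oxy]ethyl}-3-methylcyclopent-2-en-1-ol
Conditions: second-generation Hoveyda–Grubbs catalyst (H2IMes)Cl2Ru=CH(C6H4-2-Oi-Pr) (10 mol%), toluene, 80 °C, argon purge
Reagents that add atoms: none
Why: Ring-closing metathesis of two 1,1-disubstituted alkenes; a five-membered ring is the most favourable case for a tetrasubstituted alkene, and the phosphine-free catalyst at 80 °C with removal of ethylene is the usual choice for it.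

Step 12
Reactants: 17 (1S)-1-{(2R)-4-[(tert-butyldimethylsilyl)oxy]-2-(methoxymethoxy)butan-2-yl}-2-{1-[(tert-butyldimethylsilyl)oxy]ethyl}-3-methylcyclopent-2-en-1-ol
Product: 18 (1S)-2-(1-hydroxyethyl)-1-[(2R)-4-hydroxy-2-(methoxymethoxy)butan-2-yl]-3-methylcyclopent-2-en-1-ol
Conditions: Bu4NF, THF, 25 °C
Reagents that add atoms: none
Why: Fluoride cleaves both silyl ethers; the acetal and the tertiary alcohol are unaffected.

Step 13
Reactants: 18 (1S)-2-(1-hydroxyethyl)-1-[(2R)-4-hydroxy-2-(methoxymethoxy)butan-2-yl]-3-methylcyclopent-2-en-1-ol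
Product: 19 (3R)-3-[(1S)-2-acetyl-1-hydroxy-3-methylcyclopent-2-en-1-yl]-3-(methoxymethoxy)butanal
Conditions: (COCl)2, DMSO, CH2Cl2, −78 °C; Et3N, −78 to 0 °C
Reagents that add atoms: none
Why: Swern oxidation takes the primary alcohol to the aldehyde and the secondary allylic alcohol to the enone in one operation (the C6 epimers converge). The tertiary alcohol cannot be oxidised, and activated DMSO does not carry the hydroxy aldehyde, which sits partly as its five-membered lactol with O1, on to a lactone.

Step 14
Reactants: 19 (3R)-3-[(1S)-2-acetyl-1-hydroxy-3-methylcyclopent-2-en-1-yl]-3-(methoxymethoxy)butanal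
Product: 20 (1S,8S,10R)-1,8-dihydroxy-10-(methoxymethoxy)-4,10-dimethylbicyclo[5.3.0]dec-4-en-6-one
Conditions: LiN(SiMe3)2 (2.2 equiv), THF, −78 °C, slow addition of 19 (0.005 M)
Reagents that add atoms: none
Why: Intramolecular aldol addition closing the seven-membered ring. The first equivalent of base makes the lithium lactolate, which shields the aldehyde from enolisation, and the second removes a proton from the methyl ketone (C7). The lithium held by O1 and the C10 acetal oxygen keeps the opening aldehyde oxygen on its own face, so O8 should end up cis to O1 and O10 (8S).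

Step 15
Reactants: 20 (1S,8S,10R)-1,8-dihydroxy-10-(methoxymethoxy)-4,10-dimethylbicyclo[5.3.0]dec-4-en-6-one
Product: 21 (1S,8S,10R)-8-[(tert-butyldimethylsilyl)oxy]-1-hydroxy-10-(methoxymethoxy)-4,10-dimethylbicyclo[5.3.0]dec-4-en-6-one
Conditions: t-BuMe2SiCl, imidazole, DMF, 25 °C
Reagents that add atoms: tert-butyldimethylsilyl chloride, CC(C)(C)[Si](C)(C)Cl
Why: Selective silylation of the secondary alcohol; the ring-fusion tertiary alcohol does not react under these conditions.

Step 16
Reactants: 21 (1S,8S,10R)-8-[(tert-butyldimethylsilyl)oxy]-1-hydroxy-10-(methoxymethoxy)-4,10-dimethylbicyclo[5.3.0]dec-4-en-6-one; 22 hexamethylditin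
Product: 24 (1S,4R,5S,8S,10R)-8-[(tert-butyldimethylsilyl)oxy]-1-hydroxy-10-(methoxymethoxy)-4,10-dimethyl-4-(trimethylstannyl)bicyclo[5.3.0]decan-6-one, via trimethylstannyllithium 23 (not isolated)
Conditions: 22, MeLi, THF, −20 °C; then 21 (0.33 equiv), −78 °C; AcOH, THF, −78 °C
Reagents that add atoms: none
Why: Conjugate addition of a stannyl anion to a β,β-disubstituted enone (one equivalent is used up by the hydroxyl). The stannyl anion and then the proton should both enter on the convex face of the folded bicycle, syn to the C1 oxygen and anti to C10, which gives the cis ring fusion and puts tin cis to H5 (4R,5S).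

Step 17
Reactants: 24 (1S,4R,5S,8S,10R)-8-[(tert-butyldimethylsilyl)oxy]-1-hydroxy-10-(methoxymethoxy)-4,10-dimethyl-4-(trimethylstannyl)bicyclo[5.3.0]decan-6-one
Product: 25 (1S,4R,5S,8S,10R)-8-[(tert-butyldimethylsilyl)oxy]-10-(methoxymethoxy)-4,10-dimethyl-4-(trimethylstannyl)-1-[(trimethylsilyl)oxy]bicyclo[5.3.0]decan-6-one
Conditions: N-(trimethylsilyl)imidazole, CH2Cl2, 25 °C
Reagents that add atoms: N-(trimethylsilyl)imidazole, C[Si](C)(C)n1ccnc1
Why: Neutral silylation of the tertiary alcohol, so that steps 19 and 20 meet one hydroxyl only; the silyloxy group on C1 and the stannyl group on C4 also make the C5 epimer with C6 anti to both the stable one.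

Step 18
Reactants: 26 methyl 2-(acetoxymethyl)acrylate
Product: 27 methyl 3-acetoxy-2-oxopropanoate
Conditions: O3, CH2Cl2, −78 °C; Me2S, −78 to 25 °C
Reagents that add atoms: ozone, [O-][O+]=O
Why: Ozonolysis of the 1,1-disubstituted alkene gives the α-keto ester, which is used at once because it hydrates easily.

Step 19
Reactants: 25 (1S,4R,5S,8S,10R)-8-[(tert-butyldimethylsilyl)oxy]-10-(methoxymethoxy)-4,10-dimethyl-4-(trimethylstannyl)-1-[(trimethylsilyl)oxy]bicyclo[5.3.0]decan-6-one; 27 methyl 3-acetoxy-2-oxopropanoate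
Product: 29 methyl 3-acetoxy-2-hydroxy-2-[(1S,4R,5S,8S,10R)-8-[(tert-butyldimethylsilyl)oxy]-10-(methoxymethoxy)-4,10-dimethyl-6-oxo-4-(trimethylstannyl)-1-[(trimethylsilyl)oxy]bicyclo[5.3.0]decan-7-yl]propanoate, via dibutylboron enolate 28 (not isolated)
Conditions: Bu2BOTf, i-Pr2NEt, CH2Cl2, −78 °C; then 27, −78 °C; pH 7 buffer, MeOH
Reagents that add atoms: none
Why: Boron aldol addition to an activated keto carbonyl. Enolisation can only go toward C7, since C6 is the only carbonyl and C5 is a methine between two quaternary carbons. In the chair transition state (Zimmerman–Traxler) the ester of 27 should sit axial and the larger acetoxymethyl group equatorial, which fixes the C7/C11 relationship used in step 20.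

Step 20
Reactants: 29 methyl 3-acetoxy-2-hydroxy-2-[(1S,4R,5S,8S,10R)-8-[(tert-butyldimethylsilyl)oxy]-10-(methoxymethoxy)-4,10-dimethyl-6-oxo-4-(trimethylstannyl)-1-[(trimethylsilyl)oxy]bicyclo[5.3.0]decan-7-yl]propanoate
Product: 30 methyl (2Z)-3-acetoxy-2-[(1S,4R,5S,8S,10R)-8-[(tert-butyldimethylsilyl)oxy]-10-(methoxymethoxy)-4,10-dimethyl-6-oxo-4-(trimethylstannyl)-1-[(trimethylsilyl)oxy]bicyclo[5.3.0]decan-7-ylidene]propanoate
Conditions: MeO2CN(−)SO2N(+)Et3 (Burgess reagent), benzene, 50 °C
Reagents that add atoms: none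
Why: Burgess dehydration is a syn elimination through the sulfamate ester; it removes the acidic H7, and from the chair-derived adduct it should give the Z alkylidene with the ester on the side of C6. The C1 oxygen is silylated, so only the C11 hydroxyl reacts.

Step 21
Reactants: 30 methyl (2Z)-3-acetoxy-2-[(1S,4R,5S,8S,10R)-8-[(tert-butyldimethylsilyl)oxy]-10-(methoxymethoxy)-4,10-dimethyl-6-oxo-4-(trimethylstannyl)-1-[(trimethylsilyl)oxy]bicyclo[5.3.0]decan-7-ylidene]propanoate
Product: 31 methyl (2Z)-3-acetoxy-2-[(1S,4R,5S,8S,10R)-8-[(tert-butyldimethylsilyl)oxy]-1-hydroxy-10-(methoxymethoxy)-4,10-dimethyl-6-oxo-4-(trimethylstannyl)bicyclo[5.3.0]decan-7-ylidene]propanoate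
Conditions: PPTS (cat.), MeOH, 0 °C
Reagents that add atoms: none
Why: Acid-catalysed methanolysis of the tertiary trimethylsilyl ether; the tert-butyldimethylsilyl ether, the acetal and the alkylstannane are stable here. Oxa-Michael addition of the freed tertiary hydroxyl to the fully substituted C11 is not expected.

Step 22
Reactants: 31 methyl (2Z)-3-acetoxy-2-[(1S,4R,5S,8S,10R)-8-[(tert-butyldimethylsilyl)oxy]-1-hydroxy-10-(methoxymethoxy)-4,10-dimethyl-6-oxo-4-(trimethylstannyl)bicyclo[5.3.0]decan-7-ylidene]propanoate
Product: 33 methyl (2Z)-3-acetoxy-2-[(4E,8S,10R)-8-[(tert-butyldimethylsilyl)oxy]-10-(methoxymethoxy)-4,10-dimethyl-1,6-dioxocyclodec-4-en-7-ylidene]propanoate, via lead alkoxide 32 (not isolated)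
Conditions: Pb(OAc)4, CaCO3, benzene, 25 °C
Reagents that add atoms: none
Why: The tertiary alcohol exchanges onto the oxidant to give the alkoxide 32 of tetravalent lead. Lead then leaves as divalent lead with the O–Pb electron pair: the C1–O bond becomes the carbonyl, the C1–C5 σ electrons become the C4=C5 π bond, and the C4–Sn bond gives up Me3Sn+ to acetate. The closest known reaction type is the lead tetraacetate (or iodosylbenzene) fragmentation of γ-hydroxy stannanes to unsaturated ketones, the tin version of a Grob fragmentation, which has been used to expand fused stannyl carbinols to medium-ring ketones. No ring is closed by bond formation: the ten-membered ring is what is left when the bond shared by the five- and seven-membered rings is cut, so there is no entropic cost and no high dilution. No stereocentre is formed; the alkene geometry follows from 31, because C4–Sn lies anti to C1–C5 across C4–C5 and tin is cis to H5, which places C3 and C6 on opposite sides (E). The step needs C1–C5 cleavage to beat cleavage of C1–C10 and C1–C2: only C1–C5 has an anti C–Sn bond to take up the electron deficiency at C5, and a monoether of a 1,2-diol such as the C1–OH/C10–OCH2OMe pair is not normally cleaved by Pb(OAc)4 at room temperature. Because C5 lies next to the C6 carbonyl it can carry little positive charge, so the cleavage has to be concerted; the conjugation gained in the dienone should help. The alkylidene ester, the silyl ether and the acetal are inert to the oxidant.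

Step 23
Reactants: 33 methyl (2Z)-3-acetoxy-2-[(4E,8S,10R)-8-[(tert-butyldimethylsilyl)oxy]-10-(methoxymethoxy)-4,10-dimethyl-1,6-dioxocyclodec-4-en-7-ylidene]propanoate
Product: 34 methyl (2Z)-3-acetoxy-2-[(4E,8S,10R)-8-hydroxy-10-(methoxymethoxy)-4,10-dimethyl-1,6-dioxocyclodec-4-en-7-ylidene]propanoate
Conditions: HF·pyridine, pyridine, THF, 0 to 25 °C
Reagents that add atoms: none
Why: Buffered fluoride removes the secondary silyl ether while C4=C5 is still conjugated and before the lactone exists. The freed hydroxyl may sit as a transannular hemiketal with C1, but it is acylated from the open form in step 24.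

Step 24
Reactants: 34 methyl (2Z)-3-acetoxy-2-[(4E,8S,10R)-8-hydroxy-10-(methoxymethoxy)-4,10-dimethyl-1,6-dioxocyclodec-4-en-7-ylidene]propanoate
Product: 35 (1S,3R,7E)-10-[(2Z)-3-acetoxy-1-methoxy-1-oxopropan-2-ylidene]-3-(methoxymethoxy)-3,7-dimethyl-4,9-dioxocyclodec-7-en-1-yl 2-methylprop-2-enoate
Conditions: [CH2=C(Me)CO]2O, DMAP (cat.), Et3N, CH2Cl2, 0 °C
Reagents that add atoms: methacrylic anhydride, CC(=C)C(=O)OC(=O)C(C)=C
Why: DMAP-catalysed acylation of the secondary allylic alcohol; the C11 ester is trans to C8 across the alkene and cannot lactonise with it.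

Step 25
Reactants: 35 (1S,3R,7E)-10-[(2Z)-3-acetoxy-1-methoxy-1-oxopropan-2-ylidene]-3-(methoxymethoxy)-3,7-dimethyl-4,9-dioxocyclodec-7-en-1-yl 2-methylprop-2-enoate
Product: 36 (1S,3R,7E)-10-[(2Z)-3-acetoxy-1-methoxy-1-oxopropan-2-ylidene]-3-hydroxy-3,7-dimethyl-4,9-dioxocyclodec-7-en-1-yl 2-methylprop-2-enoate
Conditions: Me2BBr, CH2Cl2, −78 °C; aq. NaHCO3
Reagents that add atoms: none
Why: Bromodimethylborane cleaves methoxymethyl ethers at −78 °C and leaves esters and enones alone; the alkene is still deactivated by conjugation, so the Lewis acid cannot start a transannular reaction with the C1 carbonyl.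

Step 26
Reactants: 36 (1S,3R,7E)-10-[(2Z)-3-acetoxy-1-methoxy-1-oxopropan-2-ylidene]-3-hydroxy-3,7-dimethyl-4,9-dioxocyclodec-7-en-1-yl 2-methylprop-2-enoate
Product: 37 (1S,3R,7E)-3-acetoxy-10-[(2Z)-3-acetoxy-1-methoxy-1-oxopropan-2-ylidene]-3,7-dimethyl-4,9-dioxocyclodec-7-en-1-yl 2-methylprop-2-enoate
Conditions: Ac2O, DMAP, Et3N, CH2Cl2, 25 °C
Reagents that add atoms: acetic anhydride, CC(=O)OC(C)=O
Why: DMAP-catalysed acetylation of the tertiary α-ketol; no other hydroxyl is present, and migration of the C8 ester to the tertiary oxygen is uphill.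

Step 27
Reactants: 37 (1S,3R,7E)-3-acetoxy-10-[(2Z)-3-acetoxy-1-methoxy-1-oxopropan-2-ylidene]-3,7-dimethyl-4,9-dioxocyclodec-7-en-1-yl 2-methylprop-2-enoate
Product: 39 (4E,6R,8S,10R)-10,13-diacetoxy-8-(2-methylprop-2-enoyloxy)-1-oxogermacra-4,7(11)-dien-12,6-olide, via hydroxy ester 38 (not isolated)
Conditions: (S)-2-methyl-CBS-oxazaborolidine (20 mol%), catecholborane, toluene, −78 °C; MeOH; then PPTS (cat.), CH2Cl2, 25 °C
Reagents that add atoms: none
Why: Corey–Bakshi–Shibata reduction: the alkenyl ketone at C6 should react at −78 °C ahead of the C1 ketone, which is flanked by the quaternary C10. With the α-branched alkenyl carbon C7 as the large group and C5 as the small one, the (S)-catalyst should give the 6R alcohol. The ester, cis to C6, then closes the butenolide with loss of methanol.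

## Compound list

1 | (R)-citramalic acid, (2R)-2-hydroxy-2-methylbutanedioic acid | OC(=O)C[C@@](C)(O)C(=O)O | starting material
2 | 2-[(4R)-2,2,4-trimethyl-5-oxo-1,3-dioxolan-4-yl]acetic acid | CC1(C)OC(=O)[C@@](C)(CC(=O)O)O1 | intermediate
3 | (5R)-5-(2-hydroxyethyl)-2,2,5-trimethyl-1,3-dioxolan-4-one | CC1(C)OC(=O)[C@@](C)(CCO)O1 | intermediate (not isolated)
4 | (3R)-3-hydroxy-3-methyloxolan-2-one | O=C1OCC[C@@]1(C)O | intermediate
5 | (3R)-3-(methoxymethoxy)-3-methyloxolan-2-one | O=C1OCC[C@@]1(C)OCOC | intermediate
6 | (2R)-4-hydroxy-N-methoxy-2-(methoxymethoxy)-N,2-dimethylbutanamide | OCC[C@@](C)(OCOC)C(=O)N(C)OC | intermediate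
7 | (2R)-4-[(tert-butyldimethylsilyl)oxy]-N-methoxy-2-(methoxymethoxy)-N,2-dimethylbutanamide | CC(C)(C)[Si](C)(C)OCC[C@@](C)(OCOC)C(=O)N(C)OC | intermediate
8 | but-3-yn-2-ol (racemic) | CC(O)C#C | starting material
9 | 3-bromobut-3-en-2-ol (racemic) | CC(O)C(Br)=C | intermediate
10 | [(3-bromobut-3-en-2-yl)oxy](tert-butyl)dimethylsilane (racemic) | CC(O[Si](C)(C)C(C)(C)C)C(Br)=C | intermediate
11 | {3-[(tert-butyldimethylsilyl)oxy]but-1-en-2-yl}lithium | CC(O[Si](C)(C)C(C)(C)C)C([Li])=C | intermediate (not isolated)
12 | (5R)-2,7-bis[(tert-butyldimethylsilyl)oxy]-5-(methoxymethoxy)-5-methyl-3-methylideneheptan-4-one (10R; both epimers at C6) | CC(C)(C)[Si](C)(C)OCC[C@@](C)(OCOC)C(=O)C(=C)C(C)O[Si](C)(C)C(C)(C)C | intermediate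
13 | 3-methylbut-3-en-1-ol | CC(=C)CCO | starting material
14 | 4-bromo-2-methylbut-1-ene | CC(=C)CCBr | intermediate
15 | (3-methylbut-3-en-1-yl)magnesium bromide | CC(=C)CC[Mg]Br | intermediate (not isolated)
16 | (4S,5R)-2,7-bis[(tert-butyldimethylsilyl)oxy]-5-(methoxymethoxy)-5-methyl-3-methylidene-4-(3-methylbut-3-en-1-yl)heptan-4-ol (1S,10R; both epimers at C6) | CC(C)(C)[Si](C)(C)OCC[C@@](C)(OCOC)[C@](O)(CCC(C)=C)C(=C)C(C)O[Si](C)(C)C(C)(C)C | intermediate
17 | (1S)-1-{(2R)-4-[(tert-butyldimethylsilyl)oxy]-2-(methoxymethoxy)butan-2-yl}-2-{1-[(tert-butyldimethylsilyl)oxy]ethyl}-3-methylcyclopent-2-en-1-ol (both epimers at C6) | CC(C)(C)[Si](C)(C)OCC[C@@](C)(OCOC)[C@]1(O)CCC(C)=C1C(C)O[Si](C)(C)C(C)(C)C | intermediate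
18 | (1S)-2-(1-hydroxyethyl)-1-[(2R)-4-hydroxy-2-(methoxymethoxy)butan-2-yl]-3-methylcyclopent-2-en-1-ol (both epimers at C6) | OCC[C@@](C)(OCOC)[C@]1(O)CCC(C)=C1C(C)O | intermediate
19 | (3R)-3-[(1S)-2-acetyl-1-hydroxy-3-methylcyclopent-2-en-1-yl]-3-(methoxymethoxy)butanal (in equilibrium with its lactol) | O=CC[C@@](C)(OCOC)[C@]1(O)CCC(C)=C1C(C)=O | intermediate
20 | (1S,8S,10R)-1,8-dihydroxy-10-(methoxymethoxy)-4,10-dimethylbicyclo[5.3.0]dec-4-en-6-one (guaiane numbering) | O[C@@]12CCC(C)=C1C(=O)C[C@@H](O)C[C@@]2(C)OCOC | intermediate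
21 | (1S,8S,10R)-8-[(tert-butyldimethylsilyl)oxy]-1-hydroxy-10-(methoxymethoxy)-4,10-dimethylbicyclo[5.3.0]dec-4-en-6-one | O[C@@]12CCC(C)=C1C(=O)C[C@@H](O[Si](C)(C)C(C)(C)C)C[C@@]2(C)OCOC | intermediate
22 | hexamethylditin | C[Sn](C)(C)[Sn](C)(C)C | starting material
23 | trimethylstannyllithium | [Li][Sn](C)(C)C | intermediate (not isolated)
24 | (1S,4R,5S,8S,10R)-8-[(tert-butyldimethylsilyl)oxy]-1-hydroxy-10-(methoxymethoxy)-4,10-dimethyl-4-(trimethylstannyl)bicyclo[5.3.0]decan-6-one | O[C@@]12CC[C@@](C)([Sn](C)(C)C)[C@@H]1C(=O)C[C@@H](O[Si](C)(C)C(C)(C)C)C[C@@]2(C)OCOC | intermediate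
25 | (1S,4R,5S,8S,10R)-8-[(tert-butyldimethylsilyl)oxy]-10-(methoxymethoxy)-4,10-dimethyl-4-(trimethylstannyl)-1-[(trimethylsilyl)oxy]bicyclo[5.3.0]decan-6-one | C[Si](C)(C)O[C@@]12CC[C@@](C)([Sn](C)(C)C)[C@@H]1C(=O)C[C@@H](O[Si](C)(C)C(C)(C)C)C[C@@]2(C)OCOC | intermediate
26 | methyl 2-(acetoxymethyl)acrylate | C=C(COC(C)=O)C(=O)OC | starting material
27 | methyl 3-acetoxy-2-oxopropanoate | COC(=O)C(=O)COC(C)=O | intermediate
28 | dibutylboron enolate of 25 (C6–O–B, C6=C7) | C[Si](C)(C)O[C@@]12CC[C@@](C)([Sn](C)(C)C)[C@@H]1C(OB(CCCC)CCCC)=C[C@@H](O[Si](C)(C)C(C)(C)C)C[C@@]2(C)OCOC | intermediate (not isolated)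
29 | methyl 3-acetoxy-2-hydroxy-2-[(1S,4R,5S,8S,10R)-8-[(tert-butyldimethylsilyl)oxy]-10-(methoxymethoxy)-4,10-dimethyl-6-oxo-4-(trimethylstannyl)-1-[(trimethylsilyl)oxy]bicyclo[5.3.0]decan-7-yl]propanoate (diastereomers at C7 and C11) | C[Si](C)(C)O[C@@]12CC[C@@](C)([Sn](C)(C)C)[C@@H]1C(=O)C(C(O)(COC(C)=O)C(=O)OC)[C@@H](O[Si](C)(C)C(C)(C)C)C[C@@]2(C)OCOC | intermediate
30 | methyl (2Z)-3-acetoxy-2-[(1S,4R,5S,8S,10R)-8-[(tert-butyldimethylsilyl)oxy]-10-(methoxymethoxy)-4,10-dimethyl-6-oxo-4-(trimethylstannyl)-1-[(trimethylsilyl)oxy]bicyclo[5.3.0]decan-7-ylidene]propanoate | C[Si](C)(C)O[C@@]12CC[C@@](C)([Sn](C)(C)C)[C@@H]1C(=O)/C(=C(/COC(C)=O)C(=O)OC)[C@@H](O[Si](C)(C)C(C)(C)C)C[C@@]2(C)OCOC | intermediate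
31 | methyl (2Z)-3-acetoxy-2-[(1S,4R,5S,8S,10R)-8-[(tert-butyldimethylsilyl)oxy]-1-hydroxy-10-(methoxymethoxy)-4,10-dimethyl-6-oxo-4-(trimethylstannyl)bicyclo[5.3.0]decan-7-ylidene]propanoate | O[C@@]12CC[C@@](C)([Sn](C)(C)C)[C@@H]1C(=O)/C(=C(/COC(C)=O)C(=O)OC)[C@@H](O[Si](C)(C)C(C)(C)C)C[C@@]2(C)OCOC | intermediate
32 | triacetoxylead alkoxide of 31 (O1–Pb) | CC(=O)O[Pb](OC(C)=O)(OC(C)=O)O[C@@]12CC[C@@](C)([Sn](C)(C)C)[C@@H]1C(=O)/C(=C(/COC(C)=O)C(=O)OC)[C@@H](O[Si](C)(C)C(C)(C)C)C[C@@]2(C)OCOC | intermediate (not isolated)
33 | methyl (2Z)-3-acetoxy-2-[(4E,8S,10R)-8-[(tert-butyldimethylsilyl)oxy]-10-(methoxymethoxy)-4,10-dimethyl-1,6-dioxocyclodec-4-en-7-ylidene]propanoate (germacrane locants) | CC(C)(C)[Si](C)(C)O[C@H]1C[C@@](C)(OCOC)C(=O)CC/C(C)=C/C(=O)/C1=C(/COC(C)=O)C(=O)OC | intermediate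
34 | methyl (2Z)-3-acetoxy-2-[(4E,8S,10R)-8-hydroxy-10-(methoxymethoxy)-4,10-dimethyl-1,6-dioxocyclodec-4-en-7-ylidene]propanoate | O[C@H]1C[C@@](C)(OCOC)C(=O)CC/C(C)=C/C(=O)/C1=C(/COC(C)=O)C(=O)OC | intermediate
35 | (1S,3R,7E)-10-[(2Z)-3-acetoxy-1-methoxy-1-oxopropan-2-ylidene]-3-(methoxymethoxy)-3,7-dimethyl-4,9-dioxocyclodec-7-en-1-yl 2-methylprop-2-enoate | C=C(C)C(=O)O[C@H]1C[C@@](C)(OCOC)C(=O)CC/C(C)=C/C(=O)/C1=C(/COC(C)=O)C(=O)OC | intermediate
36 | (1S,3R,7E)-10-[(2Z)-3-acetoxy-1-methoxy-1-oxopropan-2-ylidene]-3-hydroxy-3,7-dimethyl-4,9-dioxocyclodec-7-en-1-yl 2-methylprop-2-enoate | C=C(C)C(=O)O[C@H]1C[C@@](C)(O)C(=O)CC/C(C)=C/C(=O)/C1=C(/COC(C)=O)C(=O)OC | intermediate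
37 | (1S,3R,7E)-3-acetoxy-10-[(2Z)-3-acetoxy-1-methoxy-1-oxopropan-2-ylidene]-3,7-dimethyl-4,9-dioxocyclodec-7-en-1-yl 2-methylprop-2-enoate | C=C(C)C(=O)O[C@H]1C[C@@](C)(OC(C)=O)C(=O)CC/C(C)=C/C(=O)/C1=C(/COC(C)=O)C(=O)OC | intermediate
38 | (6R)-hydroxy ester from 37 (C6 carbinol, other groups unchanged) | C=C(C)C(=O)O[C@H]1C[C@@](C)(OC(C)=O)C(=O)CC/C(C)=C/[C@@H](O)/C1=C(/COC(C)=O)C(=O)OC | intermediate (not isolated)
39 | (4E,6R,8S,10R)-10,13-diacetoxy-8-(2-methylprop-2-enoyloxy)-1-oxogermacra-4,7(11)-dien-12,6-olide | C=C(C)C(=O)O[C@H]1C[C@@](C)(OC(C)=O)C(=O)CC/C(C)=C/[C@H]2OC(=O)C(COC(C)=O)=C12 | target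

## Step count and uncertain steps

Total: 27 steps. Longest linear sequence: 23 steps, from 1 to 39 (steps 1–5, 8, 10–17, 19–27). The side branches are steps 6–7 (alkenyl arm), 9 (alkyl arm) and 18 (keto ester).

**Step 22 (key step).** The most likely failure is that the tin-assisted cleavage of C1–C5 is slow, because C5 lies next to the C6 carbonyl and gains little from the stannyl group. The lead alkoxide would then cleave the C1–C10 bond toward the oxygen-bearing C10, or the β-hydroxy ketone would lose water. The fallback removes the carbonyl before the ring expansion. From 30, NaBH4/CeCl3·7H2O in MeOH at −78 °C should reduce C6 from the face opposite the stannyl and silyloxy groups, and the hydroxy ester closes to the tricyclic stannyl butenolide F1. PPTS/MeOH gives the carbinol F2. Pb(OAc)4 then acts on a substrate whose C5 has no carbonyl neighbour and gives the germacranolide F3. HF·pyridine gives the 8-alcohol F4, methacrylic anhydride/DMAP the methacrylate F5, Me2BBr at −78 °C the tertiary alcohol F6, and Ac2O/DMAP returns to the route at 39.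

**Step 14.** The risks are poor facial selectivity at C8 if lithium chelation does not organise the closure, and β-elimination of the aldolate. The fallback accepts the elimination. From 19, K2CO3 in MeOH gives the cross-conjugated dienone F7. Copper-catalysed conjugate borylation (CuCl, NaOt-Bu, a Josiphos-type bisphosphine, B2pin2, MeOH) should add boron to C8 of the less substituted enone under control of the ligand, giving the boronate F8. NaBO3·4H2O then returns to the route at 20.

**Step 16.** The risk is delivery of the proton to C5 on the face opposite to tin, or epimerisation on work-up; this would turn the E alkene of step 22 into Z. The fallback replaces kinetic by thermodynamic control. The C5 epimer F9 is silylated as in step 17 to its trimethylsilyl ether F10. DBU (cat.) in toluene then equilibrates C5; in the silyl ether, C6 is pushed away from both the silyloxy group on C1 and the stannyl group on C4, which is the arrangement of 25, where the fallback rejoins.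

**Step 19 (seen in step 20).** The risk is a weak preference for the chair with the axial ester, or proton transfer from 27 to the enolate. After syn elimination this gives the (E) alkylidene, whose ester cannot reach O6 in step 27. The fallback separates the (E) isomer F11 and subjects it to sensitised photoisomerisation (350 nm, benzophenone, benzene). At this stage the alkylidene is the only alkene, so this re-forms the Z/E mixture, which is returned to 30.

**Step 27.** The risks are competing reduction of the C1 ketone (activated by the α-acetoxy group) and loss of facial selectivity through the ring conformation. The fallback drops the demand for chemoselectivity. From 37, excess BH3·SMe2 with the same catalyst reduces both ketones, and lactonisation gives the C1 carbinol F12 (either C1 epimer). Dess–Martin periodinane with NaHCO3 oxidises the only free hydroxyl and returns to the route at 39.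

## Further compounds

F1 | step 22 | tricyclic stannyl butenolide: 6R lactone from 30 with 1-OSiMe3, 8-OTBS, 10-OMOM, 13-OAc | C[Si](C)(C)O[C@@]12CC[C@@](C)([Sn](C)(C)C)[C@@H]1[C@H]3OC(=O)C(COC(C)=O)=C3[C@@H](O[Si](C)(C)C(C)(C)C)C[C@@]2(C)OCOC
F2 | step 22 | 1-hydroxy tricyclic stannyl butenolide (F1 without the trimethylsilyl group) | O[C@@]12CC[C@@](C)([Sn](C)(C)C)[C@@H]1[C@H]3OC(=O)C(COC(C)=O)=C3[C@@H](O[Si](C)(C)C(C)(C)C)C[C@@]2(C)OCOC
F3 | step 22 | (4E,6R,8S,10R)-13-acetoxy-8-[(tert-butyldimethylsilyl)oxy]-10-(methoxymethoxy)-1-oxogermacra-4,7(11)-dien-12,6-olide | CC(C)(C)[Si](C)(C)O[C@H]1C[C@@](C)(OCOC)C(=O)CC/C(C)=C/[C@H]2OC(=O)C(COC(C)=O)=C12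
F4 | step 22 | (4E,6R,8S,10R)-13-acetoxy-8-hydroxy-10-(methoxymethoxy)-1-oxogermacra-4,7(11)-dien-12,6-olide | O[C@H]1C[C@@](C)(OCOC)C(=O)CC/C(C)=C/[C@H]2OC(=O)C(COC(C)=O)=C12
F5 | step 22 | (4E,6R,8S,10R)-13-acetoxy-10-(methoxymethoxy)-8-(2-methylprop-2-enoyloxy)-1-oxogermacra-4,7(11)-dien-12,6-olide | C=C(C)C(=O)O[C@H]1C[C@@](C)(OCOC)C(=O)CC/C(C)=C/[C@H]2OC(=O)C(COC(C)=O)=C12
F6 | step 22 | (4E,6R,8S,10R)-13-acetoxy-10-hydroxy-8-(2-methylprop-2-enoyloxy)-1-oxogermacra-4,7(11)-dien-12,6-olide | C=C(C)C(=O)O[C@H]1C[C@@](C)(O)C(=O)CC/C(C)=C/[C@H]2OC(=O)C(COC(C)=O)=C12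
F7 | step 14 | (1S,10R)-1-hydroxy-10-(methoxymethoxy)-4,10-dimethylbicyclo[5.3.0]deca-4,7-dien-6-one | O[C@@]12CCC(C)=C1C(=O)C=CC[C@@]2(C)OCOC
F8 | step 14 | (1S,8S,10R)-1-hydroxy-10-(methoxymethoxy)-4,10-dimethyl-8-(4,4,5,5-tetramethyl-1,3,2-dioxaborolan-2-yl)bicyclo[5.3.0]dec-4-en-6-one | O[C@@]12CCC(C)=C1C(=O)C[C@@H](B3OC(C)(C)C(C)(C)O3)C[C@@]2(C)OCOC
F9 | step 16 | C5 epimer of 24 (trans ring fusion, H5 anti to tin) | O[C@@]12CC[C@@](C)([Sn](C)(C)C)[C@H]1C(=O)C[C@@H](O[Si](C)(C)C(C)(C)C)C[C@@]2(C)OCOC
F10 | step 16 | C5 epimer of 25 (trimethylsilyl ether of F9) | C[Si](C)(C)O[C@@]12CC[C@@](C)([Sn](C)(C)C)[C@H]1C(=O)C[C@@H](O[Si](C)(C)C(C)(C)C)C[C@@]2(C)OCOC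
F11 | step 19 | (2E) isomer of 30 (ester anti to C6) | C[Si](C)(C)O[C@@]12CC[C@@](C)([Sn](C)(C)C)[C@@H]1C(=O)/C(=C(\COC(C)=O)C(=O)OC)[C@@H](O[Si](C)(C)C(C)(C)C)C[C@@]2(C)OCOC
F12 | step 27 | (4E,6R,8S,10R)-10,13-diacetoxy-1-hydroxy-8-(2-methylprop-2-enoyloxy)germacra-4,7(11)-dien-12,6-olide (either C1 epimer) | C=C(C)C(=O)O[C@H]1C[C@@](C)(OC(C)=O)C(O)CC/C(C)=C/[C@H]2OC(=O)C(COC(C)=O)=C12
A1 | alternative 1 | open-chain C6 aldehyde with C13 allylic bromide, methyl ester at C12, 8-OTBS, 10-OAc | O=C/C=C(\C)CCC(=O)[C@](C)(OC(C)=O)C[C@H](O[Si](C)(C)C(C)(C)C)/C=C(\CBr)C(=O)OC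
A2 | alternative 1 | ten-membered α-methylene-γ-lactone with 8-OTBS and 10-OAc | CC(C)(C)[Si](C)(C)O[C@H]1C[C@@](C)(OC(C)=O)C(=O)CC/C(C)=C/[C@H]2OC(=O)C(=C)[C@H]12
A3 | alternative 2 | open-chain C8 aldehyde carrying the C7 enol triflate of the tetronate, 10-OTES, 13-OAc | O=CC[C@@](C)(O[Si](CC)(CC)CC)C(=O)CC/C(C)=C/[C@H]1OC(=O)C(COC(C)=O)=C1OS(=O)(=O)C(F)(F)F
A4 | alternative 2 | ten-membered germacranolide core with free C8 hydroxyl and 10-OTES | O[C@H]1C[C@@](C)(O[Si](CC)(CC)CC)C(=O)CC/C(C)=C/[C@H]2OC(=O)C(COC(C)=O)=C12
A5 | alternative 3 | C1 cyclopropanol with C4 alkenyl iodide, C8/C10 acetonide, 13-OTBS butenolide | CC1(C)O[C@H](C2=C(CO[Si](C)(C)C(C)(C)C)C(=O)O[C@@H]2/C=C(\C)I)C[C@@](C)(O1)C3(O)CC3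
A6 | alternative 3 | ten-membered germacranolide core as C8/C10 acetonide and 13-OTBS ether | CC1(C)O[C@H]2C[C@@](C)(O1)C(=O)CC/C(C)=C/[C@H]3OC(=O)C(CO[Si](C)(C)C(C)(C)C)=C23
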